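**Retrosynthetic overview**
- Acredinone B comes from its bis-MOM ether by acid cleavage of the two chelated MOM groups.
- The central Ar–C(=O)–CH2–Ar unit is cut on both sides of the carbonyl: a ring-A benzylzinc half, carbon monoxide and a ring-B aryl iodide half are joined in one late Pd-catalysed carbonylative coupling.
- Ring-A half: a benzyl chloride obtained by opening a phthalide with 2-lithio-1,3-dimethoxybenzene; the phthalide comes from a benzamide by directed ortho-metalation.
- Ring-B half: an o-iodobenzophenone made by adding the same aryllithium to an o-iodobenzaldehyde and oxidising; the iodide is placed by Comins ortho-lithiation.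
- Both halves diverge from one arene, 1-methoxy-4-(methoxymethoxy)-2-methylbenzene (from m-cresol); the dimethoxyphenyl unit comes from resorcinol. All benzene rings are bought; the only ring made is the phthalide lactone, which is opened again.

Assumption: the target SMILES contains no stereocentre (the molecule is achiral), so no asymmetric step is needed; the one transient carbinol stereocentre (compound 13) is racemic and is removed by oxidation.

**Route**

Step 1
Reactants: 1 m-cresol (3-methylphenol)
Product: 2 4-bromo-3-methylphenol
Conditions: Bu4NBr3 (1.0 equiv), CH2Cl2/MeOH, 20 °C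
Reagents that add atoms: tetrabutylammonium tribromide (Bu4N+ Br3−, written as the bromide·Br2 adduct), CCCC[N+](CCCC)(CCCC)CCCC.[Br-].BrBr
Why: Electrophilic aromatic bromination with the mild tribromide goes para to the strongly directing OH.

Step 2
Reactants: 2 4-bromo-3-methylphenol
Product: 3 1-bromo-4-(methoxymethoxy)-2-methylbenzene
Conditions: MOMCl, i-Pr2NEt, CH2Cl2, 0 °C → rt
Reagents that add atoms: chloromethyl methyl ether, COCCl
Why: O-alkylation of the phenol gives the MOM ether, which is base-stable and later serves as the ortho-metalation director.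

Step 3
Reactants: 3 1-bromo-4-(methoxymethoxy)-2-methylbenzene
Product: 4 1-methoxy-4-(methoxymethoxy)-2-methylbenzene
Conditions: NaOMe (5 equiv, in MeOH), CuBr (10 mol %), DMF, 110 °C
Reagents that add atoms: sodium methoxide, [Na+].[O-]C
Why: Ullmann-type copper-catalysed C–O coupling replaces Br by OMe, and the MOM acetal is inert to hot alkoxide.

Step 4
Reactants: 5 resorcinol (benzene-1,3-diol)
Product: 6 1,3-dimethoxybenzene
Conditions: Me2SO4, K2CO3, acetone, reflux
Reagents that add atoms: dimethyl sulfate, COS(=O)(=O)OC
Why: Williamson double O-methylation under weak-base conditions avoids C-alkylation of resorcinol.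

Step 5
Reactants: 4 1-methoxy-4-(methoxymethoxy)-2-methylbenzene
Product: 7 N,N-diethyl-5-methoxy-2-(methoxymethoxy)-4-methylbenzamide
Conditions: n-BuLi, THF, 0 °C, 1 h; then Et2NCOCl, −78 °C → rt
Reagents that add atoms: diethylcarbamoyl chloride, CCN(CC)C(=O)Cl
Why: Directed ortho-metalation occurs next to OMOM at the unhindered site (not the one flanked by CH3), and the aryllithium is trapped as the tertiary amide.

Step 6
Reactants: 7 N,N-diethyl-5-methoxy-2-(methoxymethoxy)-4-methylbenzamide
Product: 8 4-methoxy-7-(methoxymethoxy)-5-methyl-2-benzofuran-1(3H)-one (a phthalide: lactone C=O next to the OMOM carbon, CH2 next to the OMe carbon)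
Conditions: s-BuLi, TMEDA, THF, −78 °C; CH2O (gas, from cracked paraformaldehyde), −78 °C → rt; then PPTS (cat.), toluene, 60 °C
Reagents that add atoms: formaldehyde, C=O
Why: Amide-directed ortho-metalation at the only free ortho position (also activated by the adjacent OMe), hydroxymethylation, and lactonisation of the primary alcohol onto the twisted amide with loss of Et2NH under acid mild enough to keep the MOM ether.

Step 7
Reactants: 8 the phthalide; 6 1,3-dimethoxybenzene
Product: 9 (2,6-dimethoxyphenyl)[2-(hydroxymethyl)-3-methoxy-6-(methoxymethoxy)-4-methylphenyl]methanone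
Conditions: 6, n-BuLi, THF, 0 °C → rt (gives 2-lithio-1,3-dimethoxybenzene); then 8, −78 → 0 °C; aq NH4Cl
Reagents that add atoms: none
Why: Aryllithium addition to the lactone stops at the hindered lactol alkoxide, which opens on work-up to the keto alcohol (in equilibrium with its lactol); both the nucleophile and the product ketone are too hindered for a second addition.

Step 8
Reactants: 9 the keto alcohol
Product: 10 [2-(chloromethyl)-3-methoxy-6-(methoxymethoxy)-4-methylphenyl](2,6-dimethoxyphenyl)methanone
Conditions: MsCl, LiCl, 2,4,6-collidine, DMF, 0 °C → rt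
Reagents that add atoms: lithium chloride, [Li+].[Cl-]
Why: Mesylation of the primary benzylic alcohol and in situ SN2 displacement by chloride under buffered conditions that spare the MOM ether and suppress isobenzofuran formation.

Step 9
Reactants: 4 1-methoxy-4-(methoxymethoxy)-2-methylbenzene
Product: 11 5-methoxy-2-(methoxymethoxy)-4-methylbenzaldehyde
Conditions: n-BuLi, THF, 0 °C; DMF, −78 °C → rt; aq NH4Cl
Reagents that add atoms: N,N-dimethylformamide, CN(C)C=O
Why: The same OMOM-directed ortho-lithiation as in step 5, here followed by formylation with DMF.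

Step 10
Reactants: 11 5-methoxy-2-(methoxymethoxy)-4-methylbenzaldehyde
Product: 12 2-iodo-3-methoxy-6-(methoxymethoxy)-4-methylbenzaldehyde
Conditions: LiN(Me)CH2CH2NMe2, THF, −20 °C; n-BuLi (3 equiv), −20 °C; I2, −78 °C → rt; aq Na2S2O3
Reagents that add atoms: iodine, II
Why: Comins in situ α-amino alkoxide protection turns the aldehyde into a chelating director, so lithiation occurs at the position between it and the OMe group; iodination and work-up return the aldehyde.

Step 11
Reactants: 12 the iodo aldehyde; 6 1,3-dimethoxybenzene
Product: 13 (2,6-dimethoxyphenyl)[2-iodo-3-methoxy-6-(methoxymethoxy)-4-methylphenyl]methanol (racemic)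
Conditions: 6, n-BuLi, THF, 0 °C → rt; then 12, −78 °C; aq NH4Cl
Reagents that add atoms: none
Why: 1,2-Addition of the stabilised 2-lithio-1,3-dimethoxybenzene to the aldehyde at −78 °C is much faster than I/Li exchange; the new carbinol centre is racemic and is removed in the next step.

Step 12
Reactants: 13 the diaryl carbinol
Product: 14 (2,6-dimethoxyphenyl)[2-iodo-3-methoxy-6-(methoxymethoxy)-4-methylphenyl]methanone
Conditions: Dess–Martin periodinane, NaHCO3, CH2Cl2, rt
Reagents that add atoms: none
Why: Buffered Dess–Martin oxidation converts the hindered benzhydrol into the tetra-ortho-substituted benzophenone without touching the aryl iodide or the MOM ether.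

Step 13
Reactants: 10 the benzyl chloride (ring-A half); 14 the aryl iodide (ring-B half)
Product: 15 1,2-bis[2-(2,6-dimethoxybenzoyl)-6-methoxy-3-(methoxymethoxy)-5-methylphenyl]ethan-1-one (bis-MOM acredinone B)
Conditions: 10, Zn dust (activated), LiCl, THF, 25 °C (benzylzinc chloride, not isolated); then 14, PEPPSI-IPr (5 mol %), CO (3 atm), THF/NMP, 40 °C
Reagents that add atoms: carbon monoxide, [C-]#[O+]
Why: Carbonylative Negishi coupling, in which Pd(0) inserts into the hindered Ar–I bond, CO insertion gives the aroyl–Pd species, and the ketone-tolerant benzylzinc transmetalates and reductively eliminates to the deoxybenzoin; the hindered diaryl ketones are inert to organozincs.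

Step 14
Reactants: 15 bis-MOM acredinone B
Product: 16 acredinone B, 1,2-bis[2-(2,6-dimethoxybenzoyl)-3-hydroxy-6-methoxy-5-methylphenyl]ethan-1-one
Conditions: 3 M aq HCl, THF/MeOH, 40 °C
Reagents that add atoms: none
Why: Acid-catalysed acetal cleavage removes both MOM groups, which are activated by chelation to the ortho ketones, while the aryl methyl ethers are untouched and base-induced aldol or xanthone cyclisations are avoided.

**Compound list**
1 | m-cresol (3-methylphenol) | Cc1cccc(O)c1 | starting material
2 | 4-bromo-3-methylphenol | Cc1cc(O)ccc1Br | intermediate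
3 | 1-bromo-4-(methoxymethoxy)-2-methylbenzene | COCOc1ccc(Br)c(C)c1 | intermediate
4 | 1-methoxy-4-(methoxymethoxy)-2-methylbenzene | COCOc1ccc(OC)c(C)c1 | intermediate
5 | resorcinol | Oc1cccc(O)c1 | starting material
6 | 1,3-dimethoxybenzene | COc1cccc(OC)c1 | intermediate
7 | N,N-diethyl-5-methoxy-2-(methoxymethoxy)-4-methylbenzamide | CCN(CC)C(=O)c1cc(OC)c(C)cc1OCOC | intermediate
8 | 4-methoxy-7-(methoxymethoxy)-5-methyl-2-benzofuran-1(3H)-one | COCOc1cc(C)c(OC)c2COC(=O)c12 | intermediate
9 | (2,6-dimethoxyphenyl)[2-(hydroxymethyl)-3-methoxy-6-(methoxymethoxy)-4-methylphenyl]methanone | COCOc1cc(C)c(OC)c(CO)c1C(=O)c1c(OC)cccc1OC | intermediate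
10 | [2-(chloromethyl)-3-methoxy-6-(methoxymethoxy)-4-methylphenyl](2,6-dimethoxyphenyl)methanone | COCOc1cc(C)c(OC)c(CCl)c1C(=O)c1c(OC)cccc1OC | intermediate
11 | 5-methoxy-2-(methoxymethoxy)-4-methylbenzaldehyde | COCOc1cc(C)c(OC)cc1C=O | intermediate
12 | 2-iodo-3-methoxy-6-(methoxymethoxy)-4-methylbenzaldehyde | COCOc1cc(C)c(OC)c(I)c1C=O | intermediate
13 | (2,6-dimethoxyphenyl)[2-iodo-3-methoxy-6-(methoxymethoxy)-4-methylphenyl]methanol (racemic) | COCOc1cc(C)c(OC)c(I)c1C(O)c1c(OC)cccc1OC | intermediate
14 | (2,6-dimethoxyphenyl)[2-iodo-3-methoxy-6-(methoxymethoxy)-4-methylphenyl]methanone | COCOc1cc(C)c(OC)c(I)c1C(=O)c1c(OC)cccc1OC | intermediate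
15 | 1,2-bis[2-(2,6-dimethoxybenzoyl)-6-methoxy-3-(methoxymethoxy)-5-methylphenyl]ethan-1-one | COCOc1cc(C)c(OC)c(CC(=O)c2c(OC)c(C)cc(OCOC)c2C(=O)c2c(OC)cccc2OC)c1C(=O)c1c(OC)cccc1OC | intermediate
16 | acredinone B (achiral) | COc1cccc(OC)c1C(=O)c1c(O)cc(C)c(OC)c1CC(=O)c1c(OC)c(C)cc(O)c1C(=O)c1c(OC)cccc1OC | target

**Step count**
- Total steps: 14.
- Longest linear sequence: 9 steps (1, 2, 3, 5, 6, 7, 8, 13, 14; the ring-B arm 1, 2, 3, 9, 10, 11, 12, 13, 14 is equally long).

**Three steps most likely to fail, with fallbacks**
1. Step 13 (three-component carbonylative coupling of two hindered partners; direct non-carbonylative coupling or bibenzyl formation may compete). Fallback: form the bond at the aldehyde oxidation level. Convert iodo ketone 14 into the corresponding 2-aroylbenzaldehyde by Pd-catalysed reductive carbonylation (Pd(OAc)2, CO, Et3SiH), add the benzylzinc from 10 to this ring-B aldehyde (or use a CrCl2-mediated benzylation), then oxidise the resulting secondary alcohol with Dess–Martin periodinane.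
2. Step 7 (hindered aryllithium adding to a hindered phthalide; deprotonation at the lactone CH2 or no addition). Fallback: make 9 from the ring-B series by Stille hydroxymethylation of iodo ketone 14 with Bu3SnCH2OH and Pd(PPh3)4, so that both benzophenones come from the aldehyde addition/oxidation sequence.
3. Step 10 (regiochemistry of the Comins lithiation; OMOM could direct metalation to the position next to CH3). Fallback: use the amide as director. Lithiate amide 7 (s-BuLi/TMEDA), quench with I2, then reduce the tertiary amide to aldehyde 12 with Cp2Zr(H)Cl (Schwartz reagent).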